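Percent of the L and Z together charged was the unit of everything I read, and these were the flasks.

| flask | L | Z | G | remark | time |
|---|---|---|---|---|---|
| blue | 0.10 M | 1 equiv | 1.1 mol% | run made earlier |  |
| teal | 0.10 M | 0.50 equiv | 1.6 mol% | run made earlier |  |
| eta | 0.10 M | 1.00 equiv | 1.6 mol% |  | 40 min |
| epsilon | 0.20 M | 1.00 equiv | 1.6 mol% |  | 40 min |
| delta | 0.40 M | 1.00 equiv | 1.6 mol% |  | 40 min |
| theta | 0.80 M | 1.00 equiv | 1.6 mol% |  | 40 min |

| run | time / min | X / % | D / % | E / % |
|---|---|---|---|---|
| blue | 2.00 | 55 | 2 | 42 |
| blue | 4.00 | 35 | 3 | 62 |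
| blue | 6.00 | 26 | 4 | 69 |
| blue | 8.00 | 30 | 5 | 69 |
| blue | 10.0 | 26 | 2 | 68 |
| blue | 12.0 | 25 | 2 | 70 |
| blue | 15.0 | 26 | 3 | 73 |
| teal | 2.00 | 47 | 1 | 54 |
| teal | 4.00 | 32 | 7 | 66 |
| teal | 6.00 | 29 | 4 | 70 |
| teal | 8.00 | 29 | 4 | 71 |
| teal | 10.0 | 26 | 3 | 68 |
| teal | 12.0 | 27 | 3 | 70 |
| teal | 15.0 | 32 | 2 | 72 |

(scatter of a reading: 2 percentage points)

- the earlier runs were read with a standard deviation of 2 percentage points
- "hardly changes" means that all values lie within two and a half points (for a concentration: within two and a half percent of the largest)

* share of X in all that became X or D or E for eta, epsilon, delta, theta, in this order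
* the shape of the row from first to last (rises, then falls / falls all the way / falls, then rises / rises all the way / hardly changes)

Blue had levelled off by 6.00 min, so I summed its readings from there on. X over X plus E came to 27.6%, which I call the ceiling share. Teal, with a different charge of Z and G, read 28.9%. I assumed that X and E interconvert on G, each way pseudo-first-order at a given c_G, so c_G cancels from their ratio. The share asked is then the ceiling times one minus the share of D, and the ceiling bounds it from above.

From below, the question was how much D theta could hold. If D comes from Z, allowing it Z's half of the charge gave a floor of 13.8%. To tighten this, I let Z divide between capture on G and a path without G, so the odds of capture rise in step with c_G. Blue's D averaged 3.00%, which is odds of 0.0638 on its Z. Theta has 11.6 times blue's c_G, so I estimated its D at 21.3% and put the floor, as an estimate on that assumption, at 21.7%.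

The forecast gave 27.5%, 27.5%, 27.5%, 27.5%, shape "hardly changes", on the ground of “no net change in molecule count”; that lies below my ceiling and above my floor.

The flasks gave 26.0%, 25.7%, 25.1%, 24.1%, shape "hardly changes", a drop of 1.9 percentage points from eta to theta.

    L ⇌ Z (K = 0.0680, k = 0.0520 s⁻¹)
    L + G → G + X (k = 36.0 L mol⁻¹ s⁻¹)
    G + Z → G + D (k = 13.0 L mol⁻¹ s⁻¹)
    X + G ⇌ E + G, rate k4*[G]*[X] forward; the back reaction follows from the equilibrium constant (K = 2.70, k = 6.80 L mol⁻¹ s⁻¹)

My ceiling times what D left gave 26.6% for eta, with D at 3.63%, and 24.6% for theta, with D at 10.7%, which is less D than my 21.3%. The largest single effect I can name on theta's share is the back reaction of Z to L, which returns Z to L on the way to X. Theta run without that step gave 12.1% in place of 24.1%.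

The readings are simulated with made-up constants; the scatter is artificial.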